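The easy step is a division: how much incoming ligand each flask holds per starting complex charged.

in all of them: incoming ligand 0.175 M
- maple: starting complex 0.0056 M; run made earlier
- birch: starting complex 0.58 M; run made earlier
- amber: starting complex 0.010 M; time 1.0 h
- ochre: starting complex 0.030 M; time 1.0 h
- green: starting complex 0.080 M; time 1.0 h
- teal: starting complex 0.25 M; time 1.0 h
- grey: starting complex 0.80 M; time 1.0 h

- maple (time / min: complex with three exchanged / %, starting complex / %): 3.00: 1.3, 68.2; 6.00: 5.7, 47.0; 12.0: 18.4, 23.1; 20.0: 31.5, 8.8; 40.0: 40.7, 1.1
- birch (time / min: complex with three exchanged / %, starting complex / %): 3.00: 0.3, 81.5; 6.00: 0.2, 78.5; 12.0: 0.2, 77.2; 20.0: 0.2, 78.3; 40.0: 0.6, 79.0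

(each reading ± 0.3 percentage points)

- "hardly changes" means that all values lie within two and a half points (for a concentration: within two and a half percent of the largest)

* [complex with three exchanged] at the end for amber, ochre, green, teal, grey, in this order
* how the row runs (falls, then rises / rises all the way / rises, then falls / hardly changes / falls all the way)

Maple and birch carry the same 0.175 M of incoming ligand, and at that level the starting complex in maple shows a half-life of 5.75 min. Between 6.00 min and 40.0 min the starting complex in maple falls from 47.0% to 1.1%, yet the starting complex in birch changes by 1.8 percentage points around a mean reading of 78.2%. So I take birch to have consumed its 0.175 M of incoming ligand by then. On that assumption the birch readings give 1.39 for what I call the ligand cost, the incoming ligand consumed per starting complex lost. That is below the 3 exchanges a finished product takes, and the product in birch reads 0.6% at its highest.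

Grey looks nearly like birch, at 0.80 M against 0.58 M. Its ligand per complex charged, 0.219, lies below the ligand cost, so I treat incoming ligand as the limiting reagent there. At birch's cost, I reckon that the incoming ligand in grey removes 0.126 M of starting complex and leaves 84.2% of it. Teal also lies below the cost, and green lies above it, so I expect the product to drop from green to teal. My reckoning gives amounts of starting complex, not of product, so the row values are the forecast's: 0.0043 M, 0.012 M, 0.016 M, 0.004 M, 0.001 M, with the shape rises, then falls. Its words are “Teal and grey stall at early intermediates and give little product.”

The flasks give 0.00391 M, 0.00912 M, 0.0101 M, 0.00350 M, 8.92 × 10⁻⁴ M, so the shape is rises, then falls, with the turn at a charge of 0.055 M.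

    complex with two exchanged → side product (k = 0.140 min⁻¹)
    complex with one exchanged + incoming ligand ⇌ leaving ligand + complex with two exchanged (K = 140, k = 1.80 L mol⁻¹ min⁻¹)
    complex with two exchanged + incoming ligand ⇌ leaving ligand + complex with three exchanged (K = 7.60, k = 0.620 L mol⁻¹ min⁻¹)
    starting complex + incoming ligand ⇌ leaving ligand + complex with one exchanged (K = 8.40, k = 0.720 L mol⁻¹ min⁻¹)

Grey ends with 84.6% of its starting complex and 1.0% of its incoming ligand, beside the 84.2% I reckoned. Put to teal, the ligand cost gives 49.5% of starting complex left. Teal ends at 60.2%, with a ligand cost of 1.73.

The readings come from a simulation with made-up constants.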